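**Retrosynthetic overview**
- The quinone is unveiled last by oxidative demethylation of a hydroquinone dimethyl ether; before that, the lower amide C–N bond to 2-amino-3-hydroxycyclopent-2-enone (made from cyclopentane-1,3-dione) is cut.
- Lower chain: C4=C5 by vinylogous Horner–Wadsworth–Emmons olefination, aryl–C7 bond by Suzuki coupling of an aryl iodide; upper amide C–N by acylation of 3-chloro-4-iodo-2,5-dimethoxyaniline (from 2,5-dimethoxy-4-nitroaniline by chlorination, Sandmeyer iodination, reduction).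
- Key step, upper acid: a Johnson–Claisen [3,3]-sigmatropic rearrangement forms the C2–C3 bond and sets the (4E)-trisubstituted alkene; C2=C3 follows by selenoxide elimination.
- The only stereocentre (C6, R) is bought in Roche-ester-derived (S)-3-bromo-2-methylpropan-1-ol and is never a reacting atom.
- Rings: none is constructed; the benzenoid ring and the cyclopentane ring are purchased, and the benzenoid ring becomes the quinone in the final step.

Assumption: compounds 6, 8, 9, 10 and 11 are carried as epimer mixtures at a centre that is destroyed later; the target is taken as the enol tautomer drawn.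

**Step 1**
Reactants: 1 (S)-3-bromo-2-methylpropan-1-ol; 2 n-propylmagnesium bromide
Product: 3 (R)-2-methylhexan-1-ol
Conditions: 2 (3 equiv), Li2CuCl4 (5 mol %), THF/NMP, −20 °C → rt; aq. NH4Cl
Reagents that add atoms: none
Why: Copper-catalysed Kochi-type sp3–sp3 Grignard cross-coupling displaces the primary bromide after the first equivalent of 2 has masked the hydroxyl as its magnesium alkoxide; the stereocentre does not react, and its descriptor changes from S to R only because the CIP priorities change.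

**Step 2**
Reactants: 3 (R)-2-methylhexan-1-ol; 4 isopropenylmagnesium bromide
Product: 6 (3RS,4R)-2,4-dimethyloct-1-en-3-ol, via (R)-2-methylhexanal 5 (not isolated)
Conditions: (COCl)2, DMSO, CH2Cl2, −78 °C; iPr2NEt, −78 °C; then 4 (4 equiv, THF), −78 → 0 °C; aq. NH4Cl
Reagents that add atoms: none
Why: Telescoped Swern oxidation and Grignard addition keeps the volatile, epimerisable α-methyl aldehyde cold and unisolated; the new carbinol centre is formed without control but is destroyed in step 3.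

**Step 3**
Reactants: 6 (3RS,4R)-2,4-dimethyloct-1-en-3-ol; 7 triethyl orthopropionate
Product: 9 ethyl (2RS,4E,6R)-2,4,6-trimethyldec-4-enoate, via ketene acetal 8 (not isolated)
Conditions: 7 (6 equiv), EtCO2H (cat.), 140 °C, EtOH distilled off
Reagents that add atoms: none
Why: Johnson–Claisen [3,3]-sigmatropic rearrangement through a chair transition state with the sec-alkyl group equatorial forms the C2–C3 bond and the (4E)-trisubstituted alkene from either carbinol epimer; C6 is a spectator and C2 is formed as a mixture that step 4 removes.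

**Step 4**
Reactants: 9 ethyl (2RS,4E,6R)-2,4,6-trimethyldec-4-enoate
Product: 12 ethyl (2E,4E,6R)-2,4,6-trimethyldeca-2,4-dienoate, via α-phenylselanyl ester 10 (not isolated), via selenoxide 11 (not isolated)
Conditions: LiN(iPr)2, THF, −78 °C; PhSeBr, −78 °C; then 30 % H2O2, pyridine, CH2Cl2, 0 °C → rt
Reagents that add atoms: none
Why: Enolate α-selenenylation followed by selenoxide syn-elimination toward the activated allylic C3–H gives the conjugated tiglate-type (2E) dienoate, with pyridine buffering against epoxidation of the alkene by perseleninic acid.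

**Step 5**
Reactants: 12 ethyl (2E,4E,6R)-2,4,6-trimethyldeca-2,4-dienoate
Product: 13 (2E,4E,6R)-2,4,6-trimethyldeca-2,4-dienoic acid
Conditions: LiOH, THF/MeOH/H2O, 50 °C; then 1 M HCl
Reagents that add atoms: lithium hydroxide, [Li+].[OH-]
Why: Saponification by acyl–oxygen cleavage proceeds without touching the remote C6 centre or the diene geometry.

**Step 6**
Reactants: 14 2,5-dimethoxy-4-nitroaniline
Product: 15 2-chloro-3,6-dimethoxy-4-nitroaniline
Conditions: NCS, MeCN, 60 °C
Reagents that add atoms: N-chlorosuccinimide, O=C1CCC(=O)N1Cl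
Why: Electrophilic aromatic chlorination goes to the only position that is ortho to NH2, ortho to OMe and meta to NO2.

**Step 7**
Reactants: 15 2-chloro-3,6-dimethoxy-4-nitroaniline
Product: 17 3-chloro-2-iodo-1,4-dimethoxy-5-nitrobenzene, via arenediazonium hydrogensulfate 16 (not isolated)
Conditions: NaNO2, conc. H2SO4/AcOH, 0–5 °C; then KI, H2O, 0 °C → rt
Reagents that add atoms: potassium iodide, [K+].[I-]
Why: Sandmeyer-type iododediazoniation, with nitrosylsulfuric acid to diazotise the weakly basic nitroaniline, replaces NH2 by iodine at the carbon that will carry the triene.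

**Step 8**
Reactants: 17 3-chloro-2-iodo-1,4-dimethoxy-5-nitrobenzene
Product: 18 3-chloro-4-iodo-2,5-dimethoxyaniline
Conditions: Fe powder, AcOH/EtOH, 60 °C
Reagents that add atoms: none
Why: Béchamp-type dissolving-metal reduction converts NO2 to NH2 without hydrogenolysis of C–I or C–Cl.

**Step 9**
Reactants: 13 (2E,4E,6R)-2,4,6-trimethyldeca-2,4-dienoic acid; 18 3-chloro-4-iodo-2,5-dimethoxyaniline
Product: 20 (2E,4E,6R)-N-(3-chloro-4-iodo-2,5-dimethoxyphenyl)-2,4,6-trimethyldeca-2,4-dienamide, via acid chloride 19 (not isolated)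
Conditions: 13, (COCl)2, DMF (cat.), CH2Cl2, 0 °C → rt, concentrate; then 18, pyridine, CH2Cl2, 0 °C → rt
Reagents that add atoms: none
Why: N-acylation of the aniline by the preformed dienoyl chloride is fast and leaves the diene geometry and C6 untouched.

**Step 10**
Reactants: 20 (2E,4E,6R)-N-(3-chloro-4-iodo-2,5-dimethoxyphenyl)-2,4,6-trimethyldeca-2,4-dienamide; 21 (E)-2-(3,3-diethoxyprop-1-en-1-yl)-4,4,5,5-tetramethyl-1,3,2-dioxaborolane
Product: 23 (2E,4E,6R)-N-{3-chloro-2,5-dimethoxy-4-[(E)-3-oxoprop-1-en-1-yl]phenyl}-2,4,6-trimethyldeca-2,4-dienamide, via diethyl acetal 22 (not isolated)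
Conditions: PdCl2(dppf) (5 mol %), K3PO4, dioxane/H2O, 80 °C; then 1 M HCl, THF, rt
Reagents that add atoms: water, O
Why: Suzuki–Miyaura coupling, in which the zerovalent palladium catalyst inserts into C–I and not C–Cl, transfers the alkenyl group with retention of E geometry, and acetal hydrolysis then releases the enal.

**Step 11**
Reactants: 23 (2E,4E,6R)-N-{3-chloro-2,5-dimethoxy-4-[(E)-3-oxoprop-1-en-1-yl]phenyl}-2,4,6-trimethyldeca-2,4-dienamide; 24 triethyl 4-phosphonocrotonate
Product: 25 ethyl (2E,4E,6E)-7-{2-chloro-3,6-dimethoxy-4-[(2E,4E,6R)-2,4,6-trimethyldeca-2,4-dienamido]phenyl}hepta-2,4,6-trienoate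
Conditions: 24, LiN(SiMe3)2, THF, −78 °C; then 23, −78 → 0 °C
Reagents that add atoms: none
Why: Vinylogous Horner–Wadsworth–Emmons olefination of the enal by the stabilised phosphonate anion is E-selective and completes the all-E trienoate.

**Step 12**
Reactants: 25 ethyl (2E,4E,6E)-7-{2-chloro-3,6-dimethoxy-4-[(2E,4E,6R)-2,4,6-trimethyldeca-2,4-dienamido]phenyl}hepta-2,4,6-trienoate
Product: 26 (2E,4E,6E)-7-{2-chloro-3,6-dimethoxy-4-[(2E,4E,6R)-2,4,6-trimethyldeca-2,4-dienamido]phenyl}hepta-2,4,6-trienoic acid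
Conditions: LiOH, THF/MeOH/H2O, rt; then 1 M HCl
Reagents that add atoms: lithium hydroxide, [Li+].[OH-]
Why: Saponification cleaves the unhindered ethyl ester while the hindered secondary anilide survives.

**Step 13**
Reactants: 27 cyclopentane-1,3-dione
Product: 28 2-(hydroxyimino)cyclopentane-1,3-dione
Conditions: NaNO2, aq. HCl, 0–5 °C
Reagents that add atoms: sodium nitrite, [Na+].[O-]N=O
Why: C-nitrosation of the enolised 1,3-dione at C2 followed by tautomerisation gives the oxime.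

**Step 14**
Reactants: 28 2-(hydroxyimino)cyclopentane-1,3-dione
Product: 29 2-amino-3-hydroxycyclopent-2-en-1-one hydrochloride
Conditions: H2 (1 atm), 10 % Pd/C, HCl, MeOH, rt
Reagents that add atoms: hydrogen chloride, Cl
Why: Knorr-type hydrogenation of the α-oximino ketone gives the amine, which is trapped as its hydrochloride so that it does not self-condense.

**Step 15**
Reactants: 26 (2E,4E,6E)-7-{2-chloro-3,6-dimethoxy-4-[(2E,4E,6R)-2,4,6-trimethyldeca-2,4-dienamido]phenyl}hepta-2,4,6-trienoic acid; 29 2-amino-3-hydroxycyclopent-2-en-1-one hydrochloride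
Product: 31 (2E,4E,6E)-7-{2-chloro-3,6-dimethoxy-4-[(2E,4E,6R)-2,4,6-trimethyldeca-2,4-dienamido]phenyl}-N-(2-hydroxy-5-oxocyclopent-1-en-1-yl)hepta-2,4,6-trienamide, via mixed carbonic anhydride 30 (not isolated)
Conditions: iBuOCOCl, N-methylmorpholine, THF, −20 °C; then 29, Et3N, DMF, −20 °C → rt
Reagents that add atoms: none
Why: Mixed-anhydride amidation acylates the liberated amine, and any enol ester formed by O-acylation converges on the amide by O→N acyl shift.

**Step 16**
Reactants: 31 (2E,4E,6E)-7-{2-chloro-3,6-dimethoxy-4-[(2E,4E,6R)-2,4,6-trimethyldeca-2,4-dienamido]phenyl}-N-(2-hydroxy-5-oxocyclopent-1-en-1-yl)hepta-2,4,6-trienamide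
Product: 32 chinikomycin B
Conditions: (NH4)2Ce(NO3)6 (2.2 equiv), MeCN/H2O, 0 °C, 10 min
Reagents that add atoms: water, O
Why: Oxidative demethylation of the electron-rich 2,5-dimethoxyanilide is complete within minutes at 0 °C, which should outpace oxidation of the triene or the enolised aminocyclopentenone, and water supplies both quinone oxygens.

**Compound list**
1 | (S)-3-bromo-2-methylpropan-1-ol | OC[C@H](C)CBr | starting material
2 | n-propylmagnesium bromide | CCC[Mg]Br | starting material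
3 | (R)-2-methylhexan-1-ol | CCCC[C@@H](C)CO | intermediate
4 | isopropenylmagnesium bromide | CC(=C)[Mg]Br | starting material
5 | (R)-2-methylhexanal | CCCC[C@@H](C)C=O | intermediate
6 | (3RS,4R)-2,4-dimethyloct-1-en-3-ol | CCCC[C@@H](C)C(O)C(C)=C | intermediate
7 | triethyl orthopropionate (1,1,1-triethoxypropane) | CCC(OCC)(OCC)OCC | starting material
8 | (4R)-3-[(1-ethoxyprop-1-en-1-yl)oxy]-2,4-dimethyloct-1-ene (ketene acetal, C3 epimers) | CCCC[C@@H](C)C(OC(OCC)=CC)C(C)=C | intermediate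
9 | ethyl (2RS,4E,6R)-2,4,6-trimethyldec-4-enoate | CCCC[C@@H](C)/C=C(C)/CC(C)C(=O)OCC | intermediate
10 | ethyl (4E,6R)-2,4,6-trimethyl-2-(phenylselanyl)dec-4-enoate (C2 epimers) | CCCC[C@@H](C)/C=C(C)/CC(C)([Se]c1ccccc1)C(=O)OCC | intermediate
11 | ethyl (4E,6R)-2,4,6-trimethyl-2-(phenylseleninyl)dec-4-enoate (selenoxide, epimers) | CCCC[C@@H](C)/C=C(C)/CC(C)([Se](=O)c1ccccc1)C(=O)OCC | intermediate
12 | ethyl (2E,4E,6R)-2,4,6-trimethyldeca-2,4-dienoate | CCCC[C@@H](C)/C=C(C)/C=C(\C)C(=O)OCC | intermediate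
13 | (2E,4E,6R)-2,4,6-trimethyldeca-2,4-dienoic acid | CCCC[C@@H](C)/C=C(C)/C=C(\C)C(=O)O | intermediate
14 | 2,5-dimethoxy-4-nitroaniline | Nc1cc(OC)c([N+](=O)[O-])cc1OC | starting material
15 | 2-chloro-3,6-dimethoxy-4-nitroaniline | Nc1c(Cl)c(OC)c([N+](=O)[O-])cc1OC | intermediate
16 | 2-chloro-3,6-dimethoxy-4-nitrobenzenediazonium hydrogensulfate | N#[N+]c1c(Cl)c(OC)c([N+](=O)[O-])cc1OC.OS(=O)(=O)[O-] | intermediate
17 | 3-chloro-2-iodo-1,4-dimethoxy-5-nitrobenzene | Ic1c(Cl)c(OC)c([N+](=O)[O-])cc1OC | intermediate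
18 | 3-chloro-4-iodo-2,5-dimethoxyaniline | Nc1cc(OC)c(I)c(Cl)c1OC | intermediate
19 | (2E,4E,6R)-2,4,6-trimethyldeca-2,4-dienoyl chloride | CCCC[C@@H](C)/C=C(C)/C=C(\C)C(=O)Cl | intermediate
20 | (2E,4E,6R)-N-(3-chloro-4-iodo-2,5-dimethoxyphenyl)-2,4,6-trimethyldeca-2,4-dienamide | CCCC[C@@H](C)/C=C(C)/C=C(\C)C(=O)Nc1cc(OC)c(I)c(Cl)c1OC | intermediate
21 | (E)-2-(3,3-diethoxyprop-1-en-1-yl)-4,4,5,5-tetramethyl-1,3,2-dioxaborolane | CCOC(OCC)/C=C/B1OC(C)(C)C(C)(C)O1 | starting material
22 | (2E,4E,6R)-N-{3-chloro-4-[(E)-3,3-diethoxyprop-1-en-1-yl]-2,5-dimethoxyphenyl}-2,4,6-trimethyldeca-2,4-dienamide | CCCC[C@@H](C)/C=C(C)/C=C(\C)C(=O)Nc1cc(OC)c(/C=C/C(OCC)OCC)c(Cl)c1OC | intermediate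
23 | (2E,4E,6R)-N-{3-chloro-2,5-dimethoxy-4-[(E)-3-oxoprop-1-en-1-yl]phenyl}-2,4,6-trimethyldeca-2,4-dienamide | CCCC[C@@H](C)/C=C(C)/C=C(\C)C(=O)Nc1cc(OC)c(/C=C/C=O)c(Cl)c1OC | intermediate
24 | triethyl 4-phosphonocrotonate (ethyl (E)-4-(diethoxyphosphoryl)but-2-enoate) | CCOC(=O)/C=C/CP(=O)(OCC)OCC | starting material
25 | ethyl (2E,4E,6E)-7-{2-chloro-3,6-dimethoxy-4-[(2E,4E,6R)-2,4,6-trimethyldeca-2,4-dienamido]phenyl}hepta-2,4,6-trienoate | CCCC[C@@H](C)/C=C(C)/C=C(\C)C(=O)Nc1cc(OC)c(/C=C/C=C/C=C/C(=O)OCC)c(Cl)c1OC | intermediate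
26 | (2E,4E,6E)-7-{2-chloro-3,6-dimethoxy-4-[(2E,4E,6R)-2,4,6-trimethyldeca-2,4-dienamido]phenyl}hepta-2,4,6-trienoic acid | CCCC[C@@H](C)/C=C(C)/C=C(\C)C(=O)Nc1cc(OC)c(/C=C/C=C/C=C/C(=O)O)c(Cl)c1OC | intermediate
27 | cyclopentane-1,3-dione | O=C1CCC(=O)C1 | starting material
28 | 2-(hydroxyimino)cyclopentane-1,3-dione | O=C1CCC(=O)C1=NO | intermediate
29 | 2-amino-3-hydroxycyclopent-2-en-1-one hydrochloride | NC1=C(O)CCC1=O.Cl | intermediate
30 | mixed isobutyl carbonic anhydride of acid 26 | CCCC[C@@H](C)/C=C(C)/C=C(\C)C(=O)Nc1cc(OC)c(/C=C/C=C/C=C/C(=O)OC(=O)OCC(C)C)c(Cl)c1OC | intermediate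
31 | (2E,4E,6E)-7-{2-chloro-3,6-dimethoxy-4-[(2E,4E,6R)-2,4,6-trimethyldeca-2,4-dienamido]phenyl}-N-(2-hydroxy-5-oxocyclopent-1-en-1-yl)hepta-2,4,6-trienamide | CCCC[C@@H](C)/C=C(C)/C=C(\C)C(=O)Nc1cc(OC)c(/C=C/C=C/C=C/C(=O)NC2=C(O)CCC2=O)c(Cl)c1OC | intermediate
32 | chinikomycin B, (2E,4E,6E)-7-{2-chloro-3,6-dioxo-4-[(2E,4E,6R)-2,4,6-trimethyldeca-2,4-dienamido]cyclohexa-1,4-dien-1-yl}-N-(2-hydroxy-5-oxocyclopent-1-en-1-yl)hepta-2,4,6-trienamide | CCCC[C@@H](C)/C=C(C)/C=C(\C)C(=O)NC1=CC(=O)C(/C=C/C=C/C=C/C(=O)NC2=C(O)CCC2=O)=C(Cl)C1=O | target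

**Totals**
Total step count: 16.
Longest linear sequence: 11 steps (1, 2, 3, 4, 5, 9, 10, 11, 12, 15, 16).

**Three steps most likely to fail**

Step 4. The selenoxide can also eliminate toward the C2 methyl group to give the 2-methylene isomer, and the oxidant can attack the C4=C5 alkene. The fallback sets out from 9 and comes back at 12. Ester 9 is deprotonated with LiN(iPr)2 at −78 °C and brominated with CBr4 to give ethyl (4E,6R)-2-bromo-2,4,6-trimethyldec-4-enoate F1. Heating F1 with DBU in toluene at 90 °C then gives 12 by base-mediated anti-elimination under thermodynamic control, with no oxidant present; DBU also isomerises any 2-methylene ester into the conjugated (2E,4E)-dienoate.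

Step 10. The iodide is flanked by Cl and OMe, so transmetalation and reductive elimination may be slow, and protodeboronation of 21 may compete. The fallback sets out from 20 and comes back at 23. Amide 20 is deprotonated at nitrogen with MeMgCl and subjected to iodine–magnesium exchange with iPrMgCl·LiCl in THF at −20 °C. The arylmagnesium is formylated with DMF to give (2E,4E,6R)-N-(3-chloro-4-formyl-2,5-dimethoxyphenyl)-2,4,6-trimethyldeca-2,4-dienamide F2. Wittig homologation of F2 with (triphenylphosphoranylidene)acetaldehyde in toluene at 80 °C then gives the (E)-enal 23.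

Step 16. The enolised aminocyclopentenone, and to a lesser degree the triene, may not survive the cerium oxidant. The fallback sets out from 20 and comes back at 32, so the oxidation is done before either sensitive unit is present. Amide 20 is oxidised with (NH4)2Ce(NO3)6 in MeCN/H2O at 0 °C to the iodoquinone (2E,4E,6R)-N-(5-chloro-4-iodo-3,6-dioxocyclohexa-1,4-dien-1-yl)-2,4,6-trimethyldeca-2,4-dienamide F3. Separately, commercial prop-2-yn-1-ol is hydrostannylated (Bu3SnH, AIBN, 80 °C) to (E)-3-(tributylstannyl)prop-2-en-1-ol F4 and oxidised with MnO2 to (E)-3-(tributylstannyl)prop-2-enal F5. Olefination of F5 with 24 (LiN(SiMe3)2, THF, −78 °C) gives ethyl (2E,4E,6E)-7-(tributylstannyl)hepta-2,4,6-trienoate F6, which is saponified with LiOH to (2E,4E,6E)-7-(tributylstannyl)hepta-2,4,6-trienoic acid F7. Coupling of F7 with 29 through the isobutyl mixed anhydride (Et3N) gives (2E,4E,6E)-N-(2-hydroxy-5-oxocyclopent-1-en-1-yl)-7-(tributylstannyl)hepta-2,4,6-trienamide F8. A Stille coupling of F3 with F8 (Pd2(dba)3, AsPh3, DMF, rt) under neutral conditions then gives 32 directly.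

**Further compounds**
F1 | step 4 | ethyl (4E,6R)-2-bromo-2,4,6-trimethyldec-4-enoate | CCCC[C@@H](C)/C=C(C)/CC(C)(Br)C(=O)OCC
F2 | step 10 | (2E,4E,6R)-N-(3-chloro-4-formyl-2,5-dimethoxyphenyl)-2,4,6-trimethyldeca-2,4-dienamide | CCCC[C@@H](C)/C=C(C)/C=C(\C)C(=O)Nc1cc(OC)c(C=O)c(Cl)c1OC
F3 | step 16 | (2E,4E,6R)-N-(5-chloro-4-iodo-3,6-dioxocyclohexa-1,4-dien-1-yl)-2,4,6-trimethyldeca-2,4-dienamide | CCCC[C@@H](C)/C=C(C)/C=C(\C)C(=O)NC1=CC(=O)C(I)=C(Cl)C1=O
F4 | step 16 | (E)-3-(tributylstannyl)prop-2-en-1-ol | OC/C=C/[Sn](CCCC)(CCCC)CCCC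
F5 | step 16 | (E)-3-(tributylstannyl)prop-2-enal | O=C/C=C/[Sn](CCCC)(CCCC)CCCC
F6 | step 16 | ethyl (2E,4E,6E)-7-(tributylstannyl)hepta-2,4,6-trienoate | CCOC(=O)/C=C/C=C/C=C/[Sn](CCCC)(CCCC)CCCC
F7 | step 16 | (2E,4E,6E)-7-(tributylstannyl)hepta-2,4,6-trienoic acid | OC(=O)/C=C/C=C/C=C/[Sn](CCCC)(CCCC)CCCC
F8 | step 16 | (2E,4E,6E)-N-(2-hydroxy-5-oxocyclopent-1-en-1-yl)-7-(tributylstannyl)hepta-2,4,6-trienamide | O=C(/C=C/C=C/C=C/[Sn](CCCC)(CCCC)CCCC)NC1=C(O)CCC1=O
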